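The data were computed on assumed constants; the scatter is artificial.

common to all: starting material 0.50 mM
- delta: second substrate 1 mM; partner 0.35 mM; protic impurity 0.25 mM; free catalyst 18 µM; run made earlier
- beta: second substrate 1 mM; partner 0.35 mM; protic impurity 0.25 mM; free catalyst 42 µM; run made earlier
- amber: second substrate 1.00 mM; partner 0.350 mM; protic impurity 0.250 mM; free catalyst 32 µM; time 8.0 min
- violet: second substrate 1.00 mM; partner 0.350 mM; protic impurity 0.250 mM; free catalyst 13 µM; time 8.0 min

| run | time / min | catalyst intermediate A / % | starting material / % | target / % |
|---|---|---|---|---|
| delta | 0.500 | 1 | 80 | 16 |
| delta | 1.33 | 0 | 76 | 26 |
| delta | 2.50 | 2 | 73 | 26 |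
| delta | 4.00 | 4 | 73 | 25 |
| delta | 6.00 | 4 | 75 | 25 |
| beta | 0.417 | 5 | 68 | 26 |
| beta | 0.833 | 7 | 69 | 28 |
| beta | 1.50 | 2 | 67 | 29 |
| beta | 3.00 | 4 | 67 | 30 |
| beta | 6.00 | 4 | 70 | 30 |

(scatter of a reading: 1.5 percentage points)

* which of these there is most of at the end, counted by the starting material in it, amber (catalyst intermediate A / starting material / target)
* which of these there is most of at the end, counted by the starting material in it, violet (catalyst intermediate A / starting material / target)
* final amount of the leader among these, as a percentage of the starting material charged, in amber
* final amount of the leader among these, as a percentage of the starting material charged, in violet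



The easy step is the clock: in delta the starting material reads 73% at 2.50 min and 75% at 6.00 min, a shift of 2 percentage points against a scatter of 1.5 points, so the time need not be known well, and I carry that flat stretch on to 8.0 min in amber and violet.

To weigh the charges I average the last 3 readings of each run and divide the starting material gone by the partner charged, both as fractions of the starting charge. Delta holds 73.7% and gives 37.6%, while beta holds 68.0% and gives 45.7%. Catalyst rises from 3.60% of the charge in delta to 8.40% in beta, so a 10% error in amber's catalyst moves the answer by 0.76 points. If the partner acts as the limiting reagent, the same error in partner, taken at delta's ratio, moves it by 2.6 points, which is more, so the partner charge has to be known better than the catalyst charge. The protic impurity is the same in both runs, so I can't weigh it and hold it as charged.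

Now the number itself. The reach, the fraction of the starting charge removed per fraction of partner charged, read on a straight line in catalyst through delta and beta, is 42.3% in amber and, by extending that line to a catalyst charge lower than delta's, 35.9% in violet. My estimate of the starting material at the end is then 70.4% in amber and 74.8% in violet.

The forecast names starting material as leader in both, with 71% (67% to 74%) in amber and 75% (71% to 79%) in violet, and says: “Eight minutes is well into the plateau, so starting material leads in both.” My amber figure is lower than the forecast's.

Amber ends at 69.5% and violet at 75.4%, with starting material leading in both. At 8.0 min amber's partner stands at 0% of its charge, less than the 69% of starting material. Read back from that result, amber's reach is 43.6% against the 42.3% I carried.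

    starting material + free catalyst ⇌ catalyst intermediate A (K = 4900 /M, k = 30000 /M/s)
    partner + catalyst intermediate A → free catalyst + target (k = 1700 /M/s)
    second substrate + free catalyst ⇌ catalyst intermediate B (K = 2000 /M, k = 2800 /M/s)
    partner + catalyst intermediate B → free catalyst + second product (k = 2300 /M/s)
    catalyst intermediate B → spent catalyst (k = 0.00100 /s)
    second substrate → decomposition product (k = 1.20 × 10⁻⁵ /s)
    partner + protic impurity → quenched reagent (k = 51.0 /M/s)

A neighbour of amber, charged with partner at 176% of the starting charge, should by the carried reach keep 25.5% of its starting material, which puts target in front. It ends with 28.4% of starting material and 70.4% of target, and target leads.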